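**Plan**
- Retrosynthesis: after removal of three benzyl groups and two dioxolanes, the depside is cut at the bond between the ester oxygen and C4 of ring B, not at the acyl C–O bond. This gives a ring A carboxylate and a ring B aryl(2,4,6-trimethoxyphenyl)iodonium salt. Each 2-oxoheptyl chain is then cut at its benzylic CH2–C(=O) bond, back to an ortho-toluate and the Weinreb amide of hexanoic acid.
- Enabling feature: the ring A carbonyl carbon sits between the C2 oxygen substituent and the C6 side chain and is shielded. C4 of ring B has only C–H neighbours (C3 and C5) and lies para to the ester, so oxygen is joined to C4 instead of a phenol to the carbonyl.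
- Forward: both benzene rings are bought. Ring A acid takes four steps from methyl orsellinate. Ring B iodonium salt takes seven steps from methyl 2-methoxy-6-methylbenzoate, with C4 reached by sterically controlled C–H borylation/iodination. The halves are joined by carboxylate O-arylation, then ketal hydrolysis and hydrogenolysis finish the synthesis.
- Stereochemistry: the target has no stereocentre and no double-bond geometry; nothing has to be set.

Key step: step 13

Remark: the target is taken as the open-chain keto acid drawn; methyl 2-methoxy-6-methylbenzoate is assumed to be purchasable (otherwise it is one step, MeI/K2CO3, from 2-methoxy-6-methylbenzoic acid).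

**Route**

Step 1
Reactants: 1 hexanoyl chloride
Product: 2 N-methoxy-N-methylhexanamide
Conditions: MeNH(OMe)·HCl, K2CO3, CH2Cl2/H2O, 0 °C → rt
Reagents that add atoms: N,O-dimethylhydroxylamine hydrochloride, CNOC.Cl
Why: Schotten–Baumann acylation of the amine should give the Weinreb amide that later stops a benzylic anion at the ketone stage.

Step 2
Reactants: 3 methyl orsellinate
Product: 4 methyl 2,4-bis(benzyloxy)-6-methylbenzoate
Conditions: BnBr, K2CO3, DMF, 60 °C
Reagents that add atoms: benzyl bromide, BrCc1ccccc1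
Why: Williamson ether synthesis on both phenols; warming is needed because the 2-OH is hydrogen-bonded to the ester carbonyl.

Step 3
Reactants: 4 methyl 2,4-bis(benzyloxy)-6-methylbenzoate; 2 N-methoxy-N-methylhexanamide
Product: 7 methyl 2,4-bis(benzyloxy)-6-(2-oxoheptyl)benzoate, via benzylic lithium reagent 5 (not isolated), via lithium hemiaminal alkoxide 6 (not isolated)
Conditions: LiN(i-Pr)2, THF, −78 °C; then 2, −78 °C; AcOH, −78 °C
Reagents that add atoms: none
Why: Lateral (benzylic) lithiation of the ortho-toluate followed by Weinreb ketone synthesis, in which the chelated tetrahedral adduct persists until the cold acidic quench so that neither over-addition nor cyclisation of a ketone enolate onto the ester can take place.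

Step 4
Reactants: 7 methyl 2,4-bis(benzyloxy)-6-(2-oxoheptyl)benzoate
Product: 8 methyl 2,4-bis(benzyloxy)-6-[(2-pentyl-1,3-dioxolan-2-yl)methyl]benzoate
Conditions: Me3SiOCH2CH2OSiMe3, Me3SiOTf (cat.), CH2Cl2, −78 → −20 °C; pyridine quench
Reagents that add atoms: 1,2-bis(trimethylsilyloxy)ethane, C[Si](C)(C)OCCO[Si](C)(C)C
Why: Noyori ketalisation under aprotic, low-temperature conditions should protect the ketone without the enol lactonisation onto the neighbouring ester that hot protic acid could cause.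

Step 5
Reactants: 8 methyl 2,4-bis(benzyloxy)-6-[(2-pentyl-1,3-dioxolan-2-yl)methyl]benzoate
Product: 10 2,4-bis(benzyloxy)-6-[(2-pentyl-1,3-dioxolan-2-yl)methyl]benzoic acid, via sodium carboxylate 9 (not isolated)
Conditions: NaOH, DMSO/H2O, 90 °C; then aq. NaHSO4 to pH 4, 0 °C; acid used without storage
Reagents that add atoms: sodium hydroxide, [Na+].[OH-]
Why: Saponification with poorly solvated hydroxide in DMSO, chosen because the ester carbonyl is flanked by two ortho substituents; benzyl ethers and the dioxolane are inert to base, and the brief cold acidification to pH 4 should spare the ketal.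

Step 6
Reactants: 11 methyl 2-methoxy-6-methylbenzoate; 2 N-methoxy-N-methylhexanamide
Product: 14 methyl 2-methoxy-6-(2-oxoheptyl)benzoate, via benzylic lithium reagent 12 (not isolated), via lithium hemiaminal alkoxide 13 (not isolated)
Conditions: LiN(i-Pr)2, THF, −78 °C; then 2, −78 °C; AcOH, −78 °C
Reagents that add atoms: none
Why: The same lateral lithiation and Weinreb ketone synthesis as in step 3, on a toluate whose ester is again shielded from self-condensation by its two ortho substituents.

Step 7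
Reactants: 14 methyl 2-methoxy-6-(2-oxoheptyl)benzoate
Product: 15 methyl 2-methoxy-6-[(2-pentyl-1,3-dioxolan-2-yl)methyl]benzoate
Conditions: Me3SiOCH2CH2OSiMe3, Me3SiOTf (cat.), CH2Cl2, −78 → −20 °C; pyridine quench
Reagents that add atoms: 1,2-bis(trimethylsilyloxy)ethane, C[Si](C)(C)OCCO[Si](C)(C)C
Why: Noyori ketalisation as in step 4, so that the benzylic ketone is masked before any oxidant or base is used on ring B.

Step 8
Reactants: 15 methyl 2-methoxy-6-[(2-pentyl-1,3-dioxolan-2-yl)methyl]benzoate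
Product: 17 methyl 4-iodo-2-methoxy-6-[(2-pentyl-1,3-dioxolan-2-yl)methyl]benzoate, via aryl pinacol boronate 16 (not isolated)
Conditions: [Ir(OMe)(cod)]2 (cat.), 4,4'-di-tert-butyl-2,2'-bipyridine, B2pin2, THF, 80 °C; evaporate; then CuI (cat.), 1,10-phenanthroline, KI, MeOH/H2O, air, 80 °C
Reagents that add atoms: bis(pinacolato)diboron, CC1(C)OB(OC1(C)C)B1OC(C)(C)C(C)(C)O1 (boron of 16 only); potassium iodide, [K+].[I-]
Why: Iridium-catalysed C–H borylation should go to C4, the only aromatic C–H of the 1,2,3-trisubstituted ring without an ortho substituent, and copper-catalysed oxidative iodination of the boronate in the same flask is a known one-pot sequence; the methyl ester is kept here because a benzyl ester would offer competing unhindered C–H bonds.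

Step 9
Reactants: 17 methyl 4-iodo-2-methoxy-6-[(2-pentyl-1,3-dioxolan-2-yl)methyl]benzoate
Product: 19 4-iodo-2-methoxy-6-[(2-pentyl-1,3-dioxolan-2-yl)methyl]benzoic acid, via sodium carboxylate 18 (not isolated)
Conditions: NaOH, DMSO/H2O, 90 °C; then aq. NaHSO4 to pH 4, 0 °C
Reagents that add atoms: sodium hydroxide, [Na+].[OH-]
Why: Saponification of the hindered methyl ester as in step 5; the aryl iodide is not activated enough for substitution by hydroxide and the ketal is base-stable.

Step 10
Reactants: 19 4-iodo-2-methoxy-6-[(2-pentyl-1,3-dioxolan-2-yl)methyl]benzoic acid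
Product: 21 benzyl 4-iodo-2-methoxy-6-[(2-pentyl-1,3-dioxolan-2-yl)methyl]benzoate, via potassium carboxylate 20 (not isolated)
Conditions: BnBr, K2CO3, DMF, rt
Reagents that add atoms: benzyl bromide, BrCc1ccccc1
Why: Carboxylate O-alkylation (SN2 at the benzyl bromide by the potassium carboxylate that K2CO3 generates from the free acid) is indifferent to the crowding around the carbonyl and installs the ester that the final hydrogenolysis removes.

Step 11
Reactants: 21 benzyl 4-iodo-2-methoxy-6-[(2-pentyl-1,3-dioxolan-2-yl)methyl]benzoate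
Product: 22 benzyl 4-(diacetoxyiodo)-2-methoxy-6-[(2-pentyl-1,3-dioxolan-2-yl)methyl]benzoate
Conditions: 1-chloromethyl-4-fluoro-1,4-diazoniabicyclo[2.2.2]octane bis(tetrafluoroborate) (Selectfluor), Me3SiOAc, dry MeCN, rt; crude product used directly
Reagents that add atoms: trimethylsilyl acetate, CC(=O)O[Si](C)(C)C
Why: Oxidation of the aryl iodide to the trivalent iodine diacetate by electrophilic fluorine, followed by fluoride/acetate exchange driven by Me3SiF formation; the medium is anhydrous and free of strong protic acid, as the dioxolane requires.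

Step 12
Reactants: 22 benzyl 4-(diacetoxyiodo)-2-methoxy-6-[(2-pentyl-1,3-dioxolan-2-yl)methyl]benzoate; 23 1,3,5-trimethoxybenzene
Product: 25 {4-(benzyloxycarbonyl)-3-methoxy-5-[(2-pentyl-1,3-dioxolan-2-yl)methyl]phenyl}(2,4,6-trimethoxyphenyl)iodonium tosylate, via iodonium acetate 24 (not isolated)
Conditions: CF3CH2OH, rt; evaporate; CH2Cl2, repeated wash with aq. sodium p-toluenesulfonate (NaOTs); precipitation with Et2O
Reagents that add atoms: sodium p-toluenesulfonate, [Na+].Cc1ccc(S(=O)(=O)[O-])cc1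
Why: Electrophilic aromatic substitution of the very electron-rich trimethoxybenzene by the diacetoxyiodoarene, activated only by the hydrogen-bond-donating fluoroalcohol, should give the diaryliodonium acetate, and anion metathesis then replaces the nucleophilic acetate by tosylate.

Step 13
Reactants: 10 2,4-bis(benzyloxy)-6-[(2-pentyl-1,3-dioxolan-2-yl)methyl]benzoic acid; 25 ring B aryl(2,4,6-trimethoxyphenyl)iodonium tosylate
Product: 28 benzyl 4-({2,4-bis(benzyloxy)-6-[(2-pentyl-1,3-dioxolan-2-yl)methyl]benzoyl}oxy)-2-methoxy-6-[(2-pentyl-1,3-dioxolan-2-yl)methyl]benzoate, via potassium carboxylate 26 (not isolated), via iodonium carboxylate 27 (not isolated)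
Conditions: KOt-Bu (1.0 equiv), toluene, rt; then 25, 110 °C
Reagents that add atoms: none
Why: Deprotonation of 10 gives potassium carboxylate 26, which replaces tosylate on the trivalent iodine of 25 to give the T-shaped diaryl(carboxylato)iodine intermediate 27; ligand coupling then joins the carboxylate oxygen to the ipso carbon C4 of ring B and releases 2-iodo-1,3,5-trimethoxybenzene. The closest known reaction is the metal-free O-arylation of potassium carboxylates, hindered benzoates included, with diaryliodonium salts. No ring is closed and no stereocentre is formed. The step needs ring B, not the auxiliary ring, to pass to oxygen: the 2,4,6-trimethoxyphenyl group is too electron-rich to accept the carboxylate and stays on iodine, while C4 of ring B is para to the ester and has no ortho substituent. The crowded ring A carbonyl carbon is never attacked because the acid acts as the nucleophile through oxygen, and exactly one equivalent of base leaves no free alkoxide to attack the benzyl ester or cause aryne formation.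

Step 14
Reactants: 28 fully protected depside
Product: 29 benzyl 4-{[2,4-bis(benzyloxy)-6-(2-oxoheptyl)benzoyl]oxy}-2-methoxy-6-(2-oxoheptyl)benzoate
Conditions: 1 M aq. HCl, THF, rt → 40 °C
Reagents that add atoms: water, O
Why: Acid-catalysed ketal hydrolysis with dilute acid should free both ketones, while both ester carbonyls, each flanked by two ortho substituents, are too shielded for the keto enols to lactonise onto them.

Step 15
Reactants: 29 benzyl 4-{[2,4-bis(benzyloxy)-6-(2-oxoheptyl)benzoyl]oxy}-2-methoxy-6-(2-oxoheptyl)benzoate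
Product: 30 arthonioic acid
Conditions: H2 (1 atm), 10% Pd/C, EtOAc, rt
Reagents that add atoms: none
Why: Catalytic hydrogenolysis should cleave the two benzyl ethers and the benzyl ester in one neutral operation that leaves the depside ester, the aryl methyl ether and the dialkyl ketones untouched.

**Compound list**

1 | hexanoyl chloride | CCCCCC(=O)Cl | starting material
2 | N-methoxy-N-methylhexanamide | CCCCCC(=O)N(C)OC | intermediate
3 | methyl orsellinate (methyl 2,4-dihydroxy-6-methylbenzoate) | COC(=O)c1c(C)cc(O)cc1O | starting material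
4 | methyl 2,4-bis(benzyloxy)-6-methylbenzoate | COC(=O)c1c(C)cc(OCc2ccccc2)cc1OCc1ccccc1 | intermediate
5 | [3,5-bis(benzyloxy)-2-(methoxycarbonyl)benzyl]lithium | [Li]Cc1cc(OCc2ccccc2)cc(OCc2ccccc2)c1C(=O)OC | intermediate
6 | lithium 1-[3,5-bis(benzyloxy)-2-(methoxycarbonyl)phenyl]-2-[methoxy(methyl)amino]heptan-2-olate | CCCCCC([O-])(Cc1cc(OCc2ccccc2)cc(OCc2ccccc2)c1C(=O)OC)N(C)OC.[Li+] | intermediate
7 | methyl 2,4-bis(benzyloxy)-6-(2-oxoheptyl)benzoate | CCCCCC(=O)Cc1cc(OCc2ccccc2)cc(OCc2ccccc2)c1C(=O)OC | intermediate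
8 | methyl 2,4-bis(benzyloxy)-6-[(2-pentyl-1,3-dioxolan-2-yl)methyl]benzoate | CCCCCC1(OCCO1)Cc1cc(OCc2ccccc2)cc(OCc2ccccc2)c1C(=O)OC | intermediate
9 | sodium 2,4-bis(benzyloxy)-6-[(2-pentyl-1,3-dioxolan-2-yl)methyl]benzoate | CCCCCC1(OCCO1)Cc1cc(OCc2ccccc2)cc(OCc2ccccc2)c1C(=O)[O-].[Na+] | intermediate
10 | 2,4-bis(benzyloxy)-6-[(2-pentyl-1,3-dioxolan-2-yl)methyl]benzoic acid | CCCCCC1(OCCO1)Cc1cc(OCc2ccccc2)cc(OCc2ccccc2)c1C(=O)O | intermediate
11 | methyl 2-methoxy-6-methylbenzoate | COC(=O)c1c(C)cccc1OC | starting material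
12 | [3-methoxy-2-(methoxycarbonyl)benzyl]lithium | [Li]Cc1cccc(OC)c1C(=O)OC | intermediate
13 | lithium 1-[3-methoxy-2-(methoxycarbonyl)phenyl]-2-[methoxy(methyl)amino]heptan-2-olate | CCCCCC([O-])(Cc1cccc(OC)c1C(=O)OC)N(C)OC.[Li+] | intermediate
14 | methyl 2-methoxy-6-(2-oxoheptyl)benzoate | CCCCCC(=O)Cc1cccc(OC)c1C(=O)OC | intermediate
15 | methyl 2-methoxy-6-[(2-pentyl-1,3-dioxolan-2-yl)methyl]benzoate | CCCCCC1(OCCO1)Cc1cccc(OC)c1C(=O)OC | intermediate
16 | methyl 2-methoxy-6-[(2-pentyl-1,3-dioxolan-2-yl)methyl]-4-(4,4,5,5-tetramethyl-1,3,2-dioxaborolan-2-yl)benzoate | CCCCCC1(OCCO1)Cc1cc(B2OC(C)(C)C(C)(C)O2)cc(OC)c1C(=O)OC | intermediate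
17 | methyl 4-iodo-2-methoxy-6-[(2-pentyl-1,3-dioxolan-2-yl)methyl]benzoate | CCCCCC1(OCCO1)Cc1cc(I)cc(OC)c1C(=O)OC | intermediate
18 | sodium 4-iodo-2-methoxy-6-[(2-pentyl-1,3-dioxolan-2-yl)methyl]benzoate | CCCCCC1(OCCO1)Cc1cc(I)cc(OC)c1C(=O)[O-].[Na+] | intermediate
19 | 4-iodo-2-methoxy-6-[(2-pentyl-1,3-dioxolan-2-yl)methyl]benzoic acid | CCCCCC1(OCCO1)Cc1cc(I)cc(OC)c1C(=O)O | intermediate
20 | potassium 4-iodo-2-methoxy-6-[(2-pentyl-1,3-dioxolan-2-yl)methyl]benzoate | CCCCCC1(OCCO1)Cc1cc(I)cc(OC)c1C(=O)[O-].[K+] | intermediate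
21 | benzyl 4-iodo-2-methoxy-6-[(2-pentyl-1,3-dioxolan-2-yl)methyl]benzoate | CCCCCC1(OCCO1)Cc1cc(I)cc(OC)c1C(=O)OCc1ccccc1 | intermediate
22 | benzyl 4-(diacetoxyiodo)-2-methoxy-6-[(2-pentyl-1,3-dioxolan-2-yl)methyl]benzoate | CCCCCC1(OCCO1)Cc1cc(I(OC(C)=O)OC(C)=O)cc(OC)c1C(=O)OCc1ccccc1 | intermediate
23 | 1,3,5-trimethoxybenzene | COc1cc(OC)cc(OC)c1 | starting material
24 | {4-(benzyloxycarbonyl)-3-methoxy-5-[(2-pentyl-1,3-dioxolan-2-yl)methyl]phenyl}(2,4,6-trimethoxyphenyl)iodonium acetate | COc1cc(OC)c([I+]c2cc(OC)c(C(=O)OCc3ccccc3)c(CC3(CCCCC)OCCO3)c2)c(OC)c1.CC(=O)[O-] | intermediate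
25 | {4-(benzyloxycarbonyl)-3-methoxy-5-[(2-pentyl-1,3-dioxolan-2-yl)methyl]phenyl}(2,4,6-trimethoxyphenyl)iodonium tosylate | COc1cc(OC)c([I+]c2cc(OC)c(C(=O)OCc3ccccc3)c(CC3(CCCCC)OCCO3)c2)c(OC)c1.Cc1ccc(S(=O)(=O)[O-])cc1 | intermediate
26 | potassium 2,4-bis(benzyloxy)-6-[(2-pentyl-1,3-dioxolan-2-yl)methyl]benzoate | CCCCCC1(OCCO1)Cc1cc(OCc2ccccc2)cc(OCc2ccccc2)c1C(=O)[O-].[K+] | intermediate
27 | the iodonium cation of 25 with 2,4-bis(benzyloxy)-6-[(2-pentyl-1,3-dioxolan-2-yl)methyl]benzoate as the oxygen ligand on iodine | COc1cc(OC)c([I+]c2cc(OC)c(C(=O)OCc3ccccc3)c(CC3(CCCCC)OCCO3)c2)c(OC)c1.CCCCCC1(OCCO1)Cc1cc(OCc2ccccc2)cc(OCc2ccccc2)c1C(=O)[O-] | intermediate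
28 | benzyl 4-({2,4-bis(benzyloxy)-6-[(2-pentyl-1,3-dioxolan-2-yl)methyl]benzoyl}oxy)-2-methoxy-6-[(2-pentyl-1,3-dioxolan-2-yl)methyl]benzoate | CCCCCC1(OCCO1)Cc1cc(OCc2ccccc2)cc(OCc2ccccc2)c1C(=O)Oc1cc(CC2(CCCCC)OCCO2)c(C(=O)OCc2ccccc2)c(OC)c1 | intermediate
29 | benzyl 4-{[2,4-bis(benzyloxy)-6-(2-oxoheptyl)benzoyl]oxy}-2-methoxy-6-(2-oxoheptyl)benzoate | CCCCCC(=O)Cc1cc(OCc2ccccc2)cc(OCc2ccccc2)c1C(=O)Oc1cc(CC(=O)CCCCC)c(C(=O)OCc2ccccc2)c(OC)c1 | intermediate
30 | arthonioic acid, 4-{[2,4-dihydroxy-6-(2-oxoheptyl)benzoyl]oxy}-2-methoxy-6-(2-oxoheptyl)benzoic acid | CCCCCC(=O)Cc1cc(O)cc(O)c1C(=O)Oc1cc(CC(=O)CCCCC)c(C(=O)O)c(OC)c1 | target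

**Step count and risks**

Total step count: 15.
Longest linear sequence: 11 steps (step 1, then steps 6 to 15, counted from hexanoyl chloride; 10 steps from methyl 2-methoxy-6-methylbenzoate).

Steps most likely to fail:

Step 13. Ligand coupling of the doubly ortho-substituted carboxylate may be slower than thermal breakdown of the iodonium salt, or the carboxylate may be delivered in part to the auxiliary ring. The fallback closes the depside the classical way, with ring B as the nucleophile, setting out from iodide 21 and acid 10. Miyaura borylation of 21 (B2pin2, PdCl2(dppf), KOAc, dioxane, 80 °C) should give benzyl 2-methoxy-6-[(2-pentyl-1,3-dioxolan-2-yl)methyl]-4-(4,4,5,5-tetramethyl-1,3,2-dioxaborolan-2-yl)benzoate F1. Oxidation (NaBO3·4H2O, THF/H2O, rt) should then give benzyl 4-hydroxy-2-methoxy-6-[(2-pentyl-1,3-dioxolan-2-yl)methyl]benzoate F2. Acid 10 is converted under neutral conditions (1-chloro-N,N,2-trimethylprop-1-en-1-amine, CH2Cl2, 0 °C) into 2,4-bis(benzyloxy)-6-[(2-pentyl-1,3-dioxolan-2-yl)methyl]benzoyl chloride F3. The potassium phenoxide of F2 (KOt-Bu, THF, 0 °C → rt) is acylated by F3, and the route is rejoined at 28.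

Step 12. The dioxolane may be lost or the side chain oxidised while trivalent iodine is present, and exchange of acetate for tosylate may be incomplete, so that acetate competes as the nucleophile in step 13. The fallback builds the iodonium salt by ipso-substitution of an aryl stannane under neutral conditions; it sets out from iodide 21 and also bypasses step 11. Stannylation of 21 (Bu3SnSnBu3, Pd(PPh3)4, toluene, 110 °C) should give benzyl 2-methoxy-6-[(2-pentyl-1,3-dioxolan-2-yl)methyl]-4-(tributylstannyl)benzoate F4. Treatment with [hydroxy(tosyloxy)iodo]-4-methoxybenzene (CH2Cl2, 0 °C → rt) should give {4-(benzyloxycarbonyl)-3-methoxy-5-[(2-pentyl-1,3-dioxolan-2-yl)methyl]phenyl}(4-methoxyphenyl)iodonium tosylate F5. Heating F5 with the potassium carboxylate of acid 10 (KOt-Bu, toluene, 100 °C) should transfer the ester-bearing ring in preference to the anisyl group, and the route is rejoined at 28.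

Step 14. Acid may drive the freed ketones, as their enols, onto the flanking ester carbonyls (isocoumarin formation with loss of benzyl alcohol or rupture of the depside link), or hydrolysis may stop at the mono-ketal. The fallback inverts the end game and unmasks the ketones by exchange instead of aqueous acid; it sets out from 28. Hydrogenolysis (H2, 10% Pd/C, EtOAc, rt) should give 4-({2,4-dihydroxy-6-[(2-pentyl-1,3-dioxolan-2-yl)methyl]benzoyl}oxy)-2-methoxy-6-[(2-pentyl-1,3-dioxolan-2-yl)methyl]benzoic acid F6. Transketalisation to acetone (PdCl2(MeCN)2 cat., acetone, rt) should then give the target, and the route is rejoined at 30.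

**Further compounds**

F1 | step 13 | benzyl 2-methoxy-6-[(2-pentyl-1,3-dioxolan-2-yl)methyl]-4-(4,4,5,5-tetramethyl-1,3,2-dioxaborolan-2-yl)benzoate | CCCCCC1(OCCO1)Cc1cc(B2OC(C)(C)C(C)(C)O2)cc(OC)c1C(=O)OCc1ccccc1
F2 | step 13 | benzyl 4-hydroxy-2-methoxy-6-[(2-pentyl-1,3-dioxolan-2-yl)methyl]benzoate | CCCCCC1(OCCO1)Cc1cc(O)cc(OC)c1C(=O)OCc1ccccc1
F3 | step 13 | 2,4-bis(benzyloxy)-6-[(2-pentyl-1,3-dioxolan-2-yl)methyl]benzoyl chloride | CCCCCC1(OCCO1)Cc1cc(OCc2ccccc2)cc(OCc2ccccc2)c1C(=O)Cl
F4 | step 12 | benzyl 2-methoxy-6-[(2-pentyl-1,3-dioxolan-2-yl)methyl]-4-(tributylstannyl)benzoate | CCCCCC1(OCCO1)Cc1cc([Sn](CCCC)(CCCC)CCCC)cc(OC)c1C(=O)OCc1ccccc1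
F5 | step 12 | {4-(benzyloxycarbonyl)-3-methoxy-5-[(2-pentyl-1,3-dioxolan-2-yl)methyl]phenyl}(4-methoxyphenyl)iodonium tosylate | COc1ccc([I+]c2cc(OC)c(C(=O)OCc3ccccc3)c(CC3(CCCCC)OCCO3)c2)cc1.Cc1ccc(S(=O)(=O)[O-])cc1
F6 | step 14 | 4-({2,4-dihydroxy-6-[(2-pentyl-1,3-dioxolan-2-yl)methyl]benzoyl}oxy)-2-methoxy-6-[(2-pentyl-1,3-dioxolan-2-yl)methyl]benzoic acid | CCCCCC1(OCCO1)Cc1cc(O)cc(O)c1C(=O)Oc1cc(CC2(CCCCC)OCCO2)c(C(=O)O)c(OC)c1
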